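## Analysis of the target

The target is a depsidone. Ring A (the methoxy arene) and ring B (the phenol arene) are joined by an ester and by a diaryl ether, which together close a seven-membered dibenzo-1,4-dioxepinone. Ring B is also fused to a δ-lactone (an isochroman-1-one) whose C3 is a spiro ketal carbon shared with a 6-methyltetrahydropyran.

Locants used below: ring A as a benzoate (C1 carries the ester carbonyl, C2 the ether oxygen, C4 the methoxy group, C6 the 2-oxoheptyl arm); ring B as the isochromanone (C1 lactone carbonyl, C3 spiro carbon, C4 benzylic CH2, C5 ether oxygen, C6 ester oxygen, C7 hydrogen, C8 hydroxyl); the tetrahydropyran primed (O1', C2' = C3, C6' bearing the methyl).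

There are two stereocentres, the spiro carbon (S) and C6' (R), in a 1,3 relationship across O1'. The methyl and the C4 methylene are cis, so in the chair both are equatorial and the lactone oxygen is axial; this is the anomerically favoured, thermodynamic arrangement, and only C6' has to be bought as a stereocentre.

The sensitive groups are:
- the spiro acyl ketal, opened by acid and by nucleophiles;
- the aryl ester of the depsidone, an activated ester;
- the side-chain ketone, ortho to the ester carbonyl, which can enol-lactonize onto it and expel ring B;
- the hydrogen-bonded C8 phenol.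

The difficulty lies in the two links between crowded arenes: the ester joins a benzoyl group with both ortho positions occupied to a phenol, and the ether oxygen enters ring B at C5 between two substituted carbons.

The strategy rests on ring A. Its oxygens at C2 and C4 are meta, and the carboxyl carbon on C1 lies between the C2 oxygen and the C6 arm. This is the pattern a linear 3,5,7-trioxo ester adopts when its C2 closes onto its C7 carbonyl, so ring A can be grown from an open chain whose ester oxygen is already the C6 oxygen of ring B.

## Retrosynthetic reasoning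

**23 to 22.** The side-chain ketone of 23 is traced back to the dioxolane 22. No skeletal bond is cut. The gain is that the ketone stays masked through every basic and oxidative step: free, it would enolize toward ring A and attack the aryl ester, and it would offer a second aldol acceptor when ring A is formed. The forward reaction has to hydrolyse a dioxolane without opening the spiro acyl ketal irreversibly.

**22 to 21.** The ether bond between the ring A C2 oxygen and ring B C5 is cut, giving depside 21. This bond is chosen over the ester because C5 is para to the C8 phenol, the site where phenol oxidation places radical character, and because the ester is then left to be made earlier under neutral conditions. The forward reaction is an oxidative C–O coupling that closes the seven-membered ring.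

**21 to 20.** The O–methyl bond on ring A C4 is cut. In 20 this is the only hydroxyl not hydrogen-bonded to a carbonyl, so the forward methylation needs no protecting group.

**20 to 18.** Ring A is opened between C1 and C6 and its two phenol carbons are returned to ketones, which unravels 20 into the aryl 3,5,7-trioxo ester 18 (chain C1 = ester carbonyl, C9 = ketal carbon). The cut is placed here because the chain then carries the whole substitution pattern of ring A in its sequence of carbonyls, and because the hindered ester never has to be made on a finished, doubly ortho-substituted benzoic acid. The forward reaction must join chain C2 to the C7 carbonyl, dehydrate and enolize, without losing the ring B aryloxide.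

**18 to 16 and 10.** The acyl–oxygen bond of the ester is cut. The acyl part is the acylketene 17, stored as the dioxinone 16; the phenol part is the ring B resorcinol 10. Forward, heating releases 17, which must be captured by the C6 hydroxyl of 10 in preference to the chelated C8 hydroxyl, under neutral conditions that a β-polyketone tolerates.

**16 to 11, 13 and acetyl chloride.** Two Claisen-type C–C bonds are cut, C6–C7 and C4–C5 of the chain. This leads to keto-dioxinone 12 and Weinreb amide 15, then to dioxinone 11 and, through ketal ester 14, to the keto ester 13. The ketal is introduced at the start, on 13, where it is trivial.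

**10 to 7 and 5.** Debenzylation leads back to 9. In 9 the benzylic C4–C3 bond and the lactone acyl–oxygen bond are cut, giving the toluate 7 (from 6) and the lactone 5, with 8 as the open intermediate. The forward reaction needs a lateral carbanion addition and then an acid equilibration that sets the spiro centre from C6'.

**5 to 1 and 2.** The C4'–C5' bond is cut, so that hydroxy ynoate 3 (hydrogenated to 4, which lactonizes) comes from epoxide 1 and propiolate 2. The only purchased stereocentre is that of 1.

## Alternatives that were turned down

**Alternative 1:** a threefold alkyne cyclotrimerization that makes ring A and the seven-membered ring together.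
- Disconnection: ring A is cut at C1–C2, C3–C4 and C5–C6. This gives diyne A2, in which an ynoate sits on the C6 oxygen of ring B and an ethynyl ether on its C5 oxygen, and methoxyacetylene A3.
- Forward step: [Rh(cod)2]BF4 with a chelating bisphosphine (a cationic complex of monovalent rhodium) would couple the two tethered alkynes of A2 to a rhodacycle, insert A3 and release A1, the target carrying a dioxolane and a methoxymethyl ether.
- For: convergence is the highest of all plans. The ether oxygen and the ester are in place before ring A exists, so neither an oxidative coupling nor a hindered esterification is needed, and A1 is two deprotections from the target. On these points it is stronger than the chosen route.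
- Against: the tether between the alkynes has five atoms, so the metallacycle must form across a future seven-membered ring, and an aryl ester prefers the conformation that holds the ynoate away from the ether alkyne. A3 can insert in two orientations, and only one places the methoxy group at C4. A3 and the aryl ethynyl ether are volatile or labile and prone to self-trimerization. Ring B must first be made as a C5/C6 catechol with three differentiated oxygens on the acyl ketal, which is longer than the route to 10.
- Comparison: three unsecured selectivities fall on one late step with fully elaborated material. In the chosen route the regiochemistry of ring A is written into the carbon chain.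

**Alternative 2:** a squarate-derived ring expansion that builds ring B.
- Disconnection: ring B is cut between C8 and C8a and traced to the 4-alkenyl-4-hydroxycyclobutenone A5.
- Forward step: heating A5 in toluene opens the four-membered ring (4π) to a dienylketene. Its 6π closure joins the ketene carbon to the ester-bearing alkene carbon and, after tautomerization, gives hydroquinone A4.
- For: A4 already carries the C5 oxygen, so the ether position on ring B is fixed by construction. The chosen route cannot match this, since its oxidative coupling must distinguish C5 from C7. The key step is thermal and neutral.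
- Against: it solves ring B only. A5 needs a stereodefined metallated acrylate carrying the whole C4–C6' chain and several squarate manipulations. A4 is an air-sensitive hydroquinone whose two hydroxyls and isopropyl ether must be told apart, and the isopropyl ether must later be cleaved beside an acyl ketal. Ring A, an Ullmann-type etherification onto an electron-rich ring and the hindered ester all remain.
- Comparison: the chosen route reaches ring B (10) in five operations from methyl orsellinate and spends its key step on ring A and the ester together.

**Alternative 3:** a toluate anion annulation that builds the spiro lactone of ring B.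
- Disconnection: the benzylic C4–C3 bond and the lactone acyl–oxygen bond of ring B.
- Forward step: a laterally lithiated orsellinate ester adds to the six-membered (R)-lactone and the lactolate closes on the neighbouring ester, giving A6, which is the same compound as 9.
- For: it is short, and the spiro centre follows from C6' by anomeric control. On ring B it is exactly as strong as the chosen route, because this bond construction is kept as step 4.
- Against: what is turned down is the plan built around it. With ring B as the centre, ring A has to be made separately as acid A7 and esterified to a phenol. A7 is flanked by an oxygen and the arm, and its ketone must be masked to stop isocoumarin formation on activation.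
- Comparison: the chosen route forms this ester by ketene capture before ring A exists, so the risk moves from a hindered acylation to the aldol closure.

Key step: step 11

Remark: the spiro configuration of the target (S, methyl cis to the C4 methylene) is the anomerically stabilized one and is assumed to be reached by acid equilibration; LiN(i-Pr)2 and LiN(SiMe3)2 are used as purchased solutions.

## Route

Step 1
Reactants: 1 (R)-propylene oxide; 2 ethyl propiolate
Product: 3 ethyl (R)-5-hydroxyhex-2-ynoate
Conditions: 2, n-BuLi, THF, −78 °C; BF3·OEt2; then 1, −78 °C; aq. NH4Cl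
Reagents that add atoms: none
Why: Yamaguchi–Hirao alkynylation: the lithium acetylide of 2, activated by BF3·OEt2, opens the epoxide by SN2 at the unsubstituted carbon, so the R carbinol centre of 1 is carried unchanged into 3 and becomes C6' of the target.

Step 2
Reactants: 3 ethyl (R)-5-hydroxyhex-2-ynoate
Product: 5 (R)-6-methyltetrahydro-2H-pyran-2-one, via hydroxy ester 4 (not isolated)
Conditions: H2 (1 atm), Pd/C, EtOAc, rt; filter; TsOH·H2O (cat.), CH2Cl2, rt
Reagents that add atoms: none
Why: Catalytic hydrogenation saturates the alkyne to 4, and acid-catalysed lactonization of the 5-hydroxy ester (six-membered ring, loss of ethanol) gives 5; the carbinol centre is not involved and stays R.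

Step 3
Reactants: 6 methyl orsellinate
Product: 7 methyl 2,4-bis(benzyloxy)-6-methylbenzoate
Conditions: BnBr (2.5 equiv), K2CO3, DMF, 60 °C
Reagents that add atoms: benzyl bromide, BrCc1ccccc1
Why: Williamson etherification; warming in DMF also alkylates the hydrogen-bonded C2 hydroxyl, and benzyl is chosen because it survives LiN(i-Pr)2 and is later removed under neutral conditions.

Step 4
Reactants: 7 methyl 2,4-bis(benzyloxy)-6-methylbenzoate; 5 (R)-6-methyltetrahydro-2H-pyran-2-one
Product: 9 (3S,6'R)-6,8-bis(benzyloxy)-6'-methyl-3',4',5',6'-tetrahydrospiro[isochromane-3,2'-pyran]-1-one, via keto alcohol 8 (not isolated)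
Conditions: 7 (2 equiv), LiN(i-Pr)2 (2.1 equiv), THF, −78 °C; 5 (1 equiv), −78 → −40 °C; AcOH; then TsOH·H2O (cat.), CH2Cl2, rt
Reagents that add atoms: none
Why: Lateral lithiation of the ortho-toluate gives an ester-stabilized benzylic anion that adds to the lactone carbonyl (toluate anion acylation); TsOH then funnels the keto alcohol/lactol mixture 8 into the spiro acyl ketal by lactol formation and lactonization onto the methyl ester. The spiro carbon is set under thermodynamic control by C6': the chair with the methyl equatorial and the lactone oxygen axial (anomeric effect) is the required S isomer.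

Step 5
Reactants: 9 bis(benzyl) spiro lactone
Product: 10 (3S,6'R)-6,8-dihydroxy-6'-methyl-3',4',5',6'-tetrahydrospiro[isochromane-3,2'-pyran]-1-one
Conditions: H2 (1 atm), Pd/C, EtOAc, rt
Reagents that add atoms: none
Why: Hydrogenolysis of the two aryl benzyl ethers is neutral, so the acyl ketal and the lactone are left alone; neither stereocentre is touched.

Step 6
Reactants: 11 2,2,6-trimethyl-4H-1,3-dioxin-4-one
Product: 12 2,2-dimethyl-6-(2-oxopropyl)-4H-1,3-dioxin-4-one
Conditions: LiN(SiMe3)2 (2 equiv), THF, −78 °C; AcCl (1 equiv), −78 °C; aq. HCl work-up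
Reagents that add atoms: acetyl chloride, CC(Cl)=O
Why: Claisen-type C-acylation of the vinylogous lithium enolate of 11 at the C6 methyl carbon; a second equivalent of enolate is consumed because 12 is more acidic than 11.

Step 7
Reactants: 13 methyl 3-oxooctanoate
Product: 14 methyl 2-(2-pentyl-1,3-dioxolan-2-yl)acetate
Conditions: HOCH2CH2OH, TsOH·H2O (cat.), PhMe, reflux (Dean–Stark)
Reagents that add atoms: ethylene glycol, OCCO
Why: Acid-catalysed ketalization of the ketone with azeotropic removal of water; the ester is unaffected, and the dioxolane masks the future side-chain ketone until the last step.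

Step 8
Reactants: 14 methyl 2-(2-pentyl-1,3-dioxolan-2-yl)acetate
Product: 15 N-methoxy-N-methyl-2-(2-pentyl-1,3-dioxolan-2-yl)acetamide
Conditions: MeNH(OMe)·HCl, i-PrMgCl, THF, −20 → 0 °C
Reagents that add atoms: N,O-dimethylhydroxylamine hydrochloride, Cl.CNOC
Why: Aminolysis of the methyl ester by the chloromagnesium amide formed in the flask (Weinreb amide synthesis); the resulting amide acylates a carbanion once only.

Step 9
Reactants: 12 2,2-dimethyl-6-(2-oxopropyl)-4H-1,3-dioxin-4-one; 15 Weinreb amide
Product: 16 6-[2,4-dioxo-5-(2-pentyl-1,3-dioxolan-2-yl)pentyl]-2,2-dimethyl-4H-1,3-dioxin-4-one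
Conditions: 12, LiN(i-Pr)2 (2.2 equiv), THF, −78 °C; 15, −78 → −40 °C; aq. NH4Cl
Reagents that add atoms: none
Why: Crossed Claisen acylation of the dianion of 12 at its terminal, more nucleophilic carbon by the Weinreb amide; the tetrahedral chelate persists until the buffered quench, which prevents over-addition and base-induced aromatization of 16 and spares the dioxolane.

Step 10
Reactants: 16 diketo-dioxinone; 10 ring B resorcinol
Product: 18 ring B aryl 3,5,7-trioxo-8-(2-pentyl-1,3-dioxolan-2-yl)octanoate (ester at the C6 oxygen of 10), via acylketene 17 (not isolated)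
Conditions: 10 (1 equiv), PhMe, 110 °C; 16 (1.3 equiv) added slowly; crude product used directly
Reagents that add atoms: none
Why: Thermal retro-[4+2] fragmentation of the dioxinone expels acetone and gives acylketene 17, which is captured by the C6 hydroxyl of 10 (acylketene trapping, no coupling agent); the C8 hydroxyl is hydrogen-bonded to the lactone carbonyl and should stay free. Slow addition keeps the ketene dilute relative to the phenol, which favours capture over self-cyclization.

Step 11
Reactants: 18 ring B aryl triketo ester
Product: 20 ring B aryl 2,4-dihydroxy-6-[(2-pentyl-1,3-dioxolan-2-yl)methyl]benzoate, via cyclic aldol 19 (not isolated)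
Conditions: Cs2CO3 (2.5 equiv), THF, 0 °C → rt; then AcOH (excess), rt
Reagents that add atoms: none
Why: Cs2CO3 deprotonates chain C2, flanked by the aryl ester and the C3 ketone, and also the ring B C8 phenol; the C2 enolate attacks the C7 ketone to give the cyclic aldol 19, E1cB loss of water across C6–C7 and enolization of the C3 and C5 carbonyls then give aromatic ring A, and AcOH completes the dehydration without hydrolysing the dioxolane or the acyl ketal. The closest known reaction is the biomimetic aldol aromatization of 3,5,7-triketo esters obtained from diketo-dioxinones through acylketenes, which gives 6-alkyl-2,4-dihydroxybenzoates. The one ring closed is carbocyclic ring A, by a 6-(enolendo)-exo-trig aldol that forms the bond between chain C2 (ring A C1) and chain C7 (ring A C6). No lasting stereocentre is created, since the two centres of 19 are erased on aromatization, and the spiro and C6' centres are remote from any acidic hydrogen. The selectivity needed is carbon aldol at C7 over the two reactions that expel the ring B aryloxide, attack of the C5 enolate oxygen on C1 (pyranone) and of C6 on C1 (Claisen folding), and over other aldol modes. Three features of 18 secure it: the C7 ketone is a better electrophile than an ester carbonyl; the C9 ketone is locked as a dioxolane, so the C4 enolate has no six-membered aldol partner, and carbonate is too weak to enolize C8; and the ionized C8 hydroxyl means the aryloxide would have to leave as a resorcinol dianion, which makes it a poor leaving group and the ester a poor acylating agent. An aprotic solvent is used so that no alkoxide can transesterify the aryl ester.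

Step 12
Reactants: 20 depside with free ring A resorcinol
Product: 21 ring B aryl 2-hydroxy-4-methoxy-6-[(2-pentyl-1,3-dioxolan-2-yl)methyl]benzoate
Conditions: MeI (1.1 equiv), K2CO3 (1.1 equiv), acetone, rt
Reagents that add atoms: iodomethane, CI
Why: Williamson methylation under weak base: the ring A C4 hydroxyl is the only phenol not held in a hydrogen bond to a carbonyl, hence the most acidic and nucleophilic, so one equivalent of MeI should alkylate it alone. Capping it also removes the most easily oxidized phenol before step 13.

Step 13
Reactants: 21 4-O-methyl depside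
Product: 22 dioxolane-protected depsidone
Conditions: MnO2 (activated, excess), CH2Cl2, rt, dark
Reagents that add atoms: none
Why: Oxidative phenol coupling of a depside to a depsidone: MnO2 oxidizes the phenols to phenoxyl radicals, and the ring A C2 oxygen bonds to ring B C5, the position para to the C8 oxygen where spin density is highest, closing the seven-membered dioxepinone; tautomerization restores the ring B phenol. C7, the only other open site next to the ester oxygen, is ortho to the C8 oxygen and flanked by two oxygens.

Step 14
Reactants: 22 dioxolane-protected depsidone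
Product: 23 CNP0301127.1
Conditions: 1 M aq. HCl, THF, rt
Reagents that add atoms: water, O
Why: Acid-catalysed hydrolysis of the dioxolane releases the ketone; the spiro acyl ketal is already the thermodynamically preferred anomeric isomer, so any reversible opening in dilute acid returns to it, and the aryl ester and lactone should not hydrolyse at room temperature.

## Compound list

1 | (R)-propylene oxide [(R)-2-methyloxirane] | C[C@@H]1CO1 | starting material
2 | ethyl propiolate | CCOC(=O)C#C | starting material
3 | ethyl (R)-5-hydroxyhex-2-ynoate | CCOC(=O)C#CC[C@@H](C)O | intermediate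
4 | ethyl (R)-5-hydroxyhexanoate (not isolated) | CCOC(=O)CCC[C@@H](C)O | intermediate
5 | (R)-6-methyltetrahydro-2H-pyran-2-one | C[C@@H]1CCCC(=O)O1 | intermediate
6 | methyl orsellinate (methyl 2,4-dihydroxy-6-methylbenzoate) | COC(=O)c1c(C)cc(O)cc1O | starting material
7 | methyl 2,4-bis(benzyloxy)-6-methylbenzoate | COC(=O)c1c(C)cc(OCc2ccccc2)cc1OCc1ccccc1 | intermediate
8 | methyl 2,4-bis(benzyloxy)-6-[(6R)-6-hydroxy-2-oxoheptyl]benzoate (open form of its lactol; not isolated) | COC(=O)c1c(CC(=O)CCC[C@@H](C)O)cc(OCc2ccccc2)cc1OCc1ccccc1 | intermediate
9 | (3S,6'R)-6,8-bis(benzyloxy)-6'-methyl-3',4',5',6'-tetrahydrospiro[isochromane-3,2'-pyran]-1-one | c1ccc(cc1)COc1cc(OCc2ccccc2)c2c(c1)C[C@]1(CCC[C@@H](C)O1)OC2=O | intermediate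
10 | (3S,6'R)-6,8-dihydroxy-6'-methyl-3',4',5',6'-tetrahydrospiro[isochromane-3,2'-pyran]-1-one | Oc1cc(O)c2c(c1)C[C@]1(CCC[C@@H](C)O1)OC2=O | intermediate
11 | 2,2,6-trimethyl-4H-1,3-dioxin-4-one | CC1=CC(=O)OC(C)(C)O1 | starting material
12 | 2,2-dimethyl-6-(2-oxopropyl)-4H-1,3-dioxin-4-one | CC(=O)CC1=CC(=O)OC(C)(C)O1 | intermediate
13 | methyl 3-oxooctanoate | CCCCCC(=O)CC(=O)OC | starting material
14 | methyl 2-(2-pentyl-1,3-dioxolan-2-yl)acetate | CCCCCC1(OCCO1)CC(=O)OC | intermediate
15 | N-methoxy-N-methyl-2-(2-pentyl-1,3-dioxolan-2-yl)acetamide | CCCCCC1(OCCO1)CC(=O)N(C)OC | intermediate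
16 | 6-[2,4-dioxo-5-(2-pentyl-1,3-dioxolan-2-yl)pentyl]-2,2-dimethyl-4H-1,3-dioxin-4-one | CCCCCC1(OCCO1)CC(=O)CC(=O)CC1=CC(=O)OC(C)(C)O1 | intermediate
17 | 3,5,7-trioxo-8-(2-pentyl-1,3-dioxolan-2-yl)oct-1-en-1-one (acylketene; not isolated) | CCCCCC1(OCCO1)CC(=O)CC(=O)CC(=O)C=C=O | intermediate
18 | (3S,6'R)-8-hydroxy-6'-methyl-1-oxo-3',4',5',6'-tetrahydrospiro[isochromane-3,2'-pyran]-6-yl 3,5,7-trioxo-8-(2-pentyl-1,3-dioxolan-2-yl)octanoate | CCCCCC1(OCCO1)CC(=O)CC(=O)CC(=O)CC(=O)Oc1cc(O)c2c(c1)C[C@]1(CCC[C@@H](C)O1)OC2=O | intermediate
19 | (3S,6'R)-8-hydroxy-6'-methyl-1-oxo-3',4',5',6'-tetrahydrospiro[isochromane-3,2'-pyran]-6-yl 2-hydroxy-4,6-dioxo-2-[(2-pentyl-1,3-dioxolan-2-yl)methyl]cyclohexane-1-carboxylate (cyclic aldol, mixture at its two transient centres; not isolated) | CCCCCC1(OCCO1)CC1(O)CC(=O)CC(=O)C1C(=O)Oc1cc(O)c2c(c1)C[C@]1(CCC[C@@H](C)O1)OC2=O | intermediate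
20 | (3S,6'R)-8-hydroxy-6'-methyl-1-oxo-3',4',5',6'-tetrahydrospiro[isochromane-3,2'-pyran]-6-yl 2,4-dihydroxy-6-[(2-pentyl-1,3-dioxolan-2-yl)methyl]benzoate | CCCCCC1(OCCO1)Cc1cc(O)cc(O)c1C(=O)Oc1cc(O)c2c(c1)C[C@]1(CCC[C@@H](C)O1)OC2=O | intermediate
21 | (3S,6'R)-8-hydroxy-6'-methyl-1-oxo-3',4',5',6'-tetrahydrospiro[isochromane-3,2'-pyran]-6-yl 2-hydroxy-4-methoxy-6-[(2-pentyl-1,3-dioxolan-2-yl)methyl]benzoate | CCCCCC1(OCCO1)Cc1cc(OC)cc(O)c1C(=O)Oc1cc(O)c2c(c1)C[C@]1(CCC[C@@H](C)O1)OC2=O | intermediate
22 | depsidone 23 with its side-chain ketone as the ethylene ketal, i.e. a (2-pentyl-1,3-dioxolan-2-yl)methyl group at ring A C6; (3S,6'R) | CCCCCC1(OCCO1)Cc1cc(OC)cc2c1C(=O)Oc1cc(O)c3c(c1O2)C[C@]1(CCC[C@@H](C)O1)OC3=O | intermediate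
23 | CNP0301127.1: depsidone in which ring A (C4 methoxy, C6 2-oxoheptyl) is joined to ring B of 10 by the C1 carboxylate ester at the C6 oxygen and by a C2–O–C5 ether; C8 hydroxyl free; (3S,6'R) | CCCCCC(=O)Cc1cc(OC)cc2c1C(=O)Oc1cc(O)c3c(c1O2)C[C@]1(CCC[C@@H](C)O1)OC3=O | target

## Step count and least certain steps

Total step count: 14. Longest linear sequence: 9 steps (1, 2, 4, 5, 10, 11, 12, 13, 14).

**Step 11 (key step).**
- Risk: loss of the ring B aryloxide, through O-acylation to a pyranone, through Claisen folding, or through E1cB reversal to the acylketene. The ester is an activated aryl ester, whereas the established cases of this aromatization use alkyl esters.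
- Fallback: sets out from 16 and comes back at 21. The aldol is run on an alkyl ester and the depside bond is made afterwards by a classical coupling.
  - 16 is heated with benzyl alcohol in toluene to give benzyl 3,5,7-trioxo-8-(2-pentyl-1,3-dioxolan-2-yl)octanoate F1.
  - Cs2CO3 in MeOH and then AcOH carry F1 through the benzyl cyclic aldol F2 to benzyl 2,4-dihydroxy-6-[(2-pentyl-1,3-dioxolan-2-yl)methyl]benzoate F3.
  - MeI/K2CO3 gives benzyl 2-hydroxy-4-methoxy-6-[(2-pentyl-1,3-dioxolan-2-yl)methyl]benzoate F4.
  - Hydrogenolysis over Pd/C frees 2-hydroxy-4-methoxy-6-[(2-pentyl-1,3-dioxolan-2-yl)methyl]benzoic acid F5.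
  - F5 is condensed with the C6 hydroxyl of 10 by N,N'-dicyclohexylcarbodiimide in toluene to give 21.

**Step 10.**
- Risk: capture of the acylketene by its own enolized C5 carbonyl outrunning addition of a weakly nucleophilic para-acyl phenol, with some acylation at the C8 hydroxyl.
- Fallback: sets out from 16 and 10 and comes back at 20. Ring A is aromatized before the ester is made.
  - Et3N in CH2Cl2 converts 16 into 7-hydroxy-2,2-dimethyl-5-[(2-pentyl-1,3-dioxolan-2-yl)methyl]-4H-1,3-benzodioxin-4-one F6.
  - Irradiation of F6 at about 300 nm in CH2Cl2 with 10 expels acetone and gives the quinoketene 3-hydroxy-6-(oxomethylidene)-5-[(2-pentyl-1,3-dioxolan-2-yl)methyl]cyclohexa-2,4-dien-1-one F7.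
  - F7 has no internal trap and is taken up by the C6 hydroxyl of 10 to give 20.

**Step 13.**
- Risk: coupling at C7 instead of C5, intermolecular coupling, or further oxidation of electron-rich ring A. Radical phenol coupling is steered only by spin density and ring size.
- Fallback: sets out from 10 and comes back at 22. The oxidation is replaced by a polar, copper-catalysed etherification at a pre-marked carbon.
  - N-iodosuccinimide iodinates 10 para to the C8 hydroxyl, giving (3S,6'R)-6,8-dihydroxy-5-iodo-6'-methyl-3',4',5',6'-tetrahydrospiro[isochromane-3,2'-pyran]-1-one F8.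
  - F8 is taken through the operations of steps 10 to 12: the iodo aryl triketo ester F9, the iodo cyclic aldol F10, the iodo depside F11 and its ring A 4-O-methyl ether F12.
  - Intramolecular Ullmann etherification of F12 (CuI, picolinic acid, K3PO4, DMSO, 80 °C) joins the ring A C2 oxygen to C5 and gives 22.

**Step 4.**
- Risk: collapse of the lactolate to the ketone, then enolization or a second addition, and closure to an enol lactone in place of the spiro lactone, so that the acid equilibration stays incomplete.
- Fallback: sets out from 5 and 7 and comes back at 9. An acyl donor that adds once is used, and the hydroxyl is protected.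
  - MeNH(OMe)·HCl/AlMe3 opens 5 to (R)-5-hydroxy-N-methoxy-N-methylhexanamide F13.
  - TBSCl/imidazole gives (R)-5-(tert-butyldimethylsilyloxy)-N-methoxy-N-methylhexanamide F14.
  - The lateral anion of 7 is acylated by F14 to give methyl 2,4-bis(benzyloxy)-6-[(6R)-6-(tert-butyldimethylsilyloxy)-2-oxoheptyl]benzoate F15.
  - Aqueous HCl in THF removes the silyl group to give 8, and TsOH in CH2Cl2 closes 8 to 9.

## Further compounds

F1 | step 11 | benzyl 3,5,7-trioxo-8-(2-pentyl-1,3-dioxolan-2-yl)octanoate | CCCCCC1(OCCO1)CC(=O)CC(=O)CC(=O)CC(=O)OCc1ccccc1
F2 | step 11 | benzyl 2-hydroxy-4,6-dioxo-2-[(2-pentyl-1,3-dioxolan-2-yl)methyl]cyclohexane-1-carboxylate (transient) | CCCCCC1(OCCO1)CC1(O)CC(=O)CC(=O)C1C(=O)OCc1ccccc1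
F3 | step 11 | benzyl 2,4-dihydroxy-6-[(2-pentyl-1,3-dioxolan-2-yl)methyl]benzoate | CCCCCC1(OCCO1)Cc1cc(O)cc(O)c1C(=O)OCc1ccccc1
F4 | step 11 | benzyl 2-hydroxy-4-methoxy-6-[(2-pentyl-1,3-dioxolan-2-yl)methyl]benzoate | CCCCCC1(OCCO1)Cc1cc(OC)cc(O)c1C(=O)OCc1ccccc1
F5 | step 11 | 2-hydroxy-4-methoxy-6-[(2-pentyl-1,3-dioxolan-2-yl)methyl]benzoic acid | CCCCCC1(OCCO1)Cc1cc(OC)cc(O)c1C(=O)O
F6 | step 10 | 7-hydroxy-2,2-dimethyl-5-[(2-pentyl-1,3-dioxolan-2-yl)methyl]-4H-1,3-benzodioxin-4-one | CCCCCC1(OCCO1)Cc1cc(O)cc2OC(C)(C)OC(=O)c12
F7 | step 10 | 3-hydroxy-6-(oxomethylidene)-5-[(2-pentyl-1,3-dioxolan-2-yl)methyl]cyclohexa-2,4-dien-1-one (quinoketene, transient) | O=C=C1C(=O)C=C(O)C=C1CC1(OCCO1)CCCCC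
F8 | step 13 | (3S,6'R)-6,8-dihydroxy-5-iodo-6'-methyl-3',4',5',6'-tetrahydrospiro[isochromane-3,2'-pyran]-1-one | Oc1cc(O)c2c(c1I)C[C@]1(CCC[C@@H](C)O1)OC2=O
F9 | step 13 | (3S,6'R)-8-hydroxy-5-iodo-6'-methyl-1-oxo-3',4',5',6'-tetrahydrospiro[isochromane-3,2'-pyran]-6-yl 3,5,7-trioxo-8-(2-pentyl-1,3-dioxolan-2-yl)octanoate | CCCCCC1(OCCO1)CC(=O)CC(=O)CC(=O)CC(=O)Oc1cc(O)c2c(c1I)C[C@]1(CCC[C@@H](C)O1)OC2=O
F10 | step 13 | 5-iodo analogue of cyclic aldol 19 (transient) | CCCCCC1(OCCO1)CC1(O)CC(=O)CC(=O)C1C(=O)Oc1cc(O)c2c(c1I)C[C@]1(CCC[C@@H](C)O1)OC2=O
F11 | step 13 | 5-iodo analogue of depside 20 | CCCCCC1(OCCO1)Cc1cc(O)cc(O)c1C(=O)Oc1cc(O)c2c(c1I)C[C@]1(CCC[C@@H](C)O1)OC2=O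
F12 | step 13 | 5-iodo analogue of 4-O-methyl depside 21 | CCCCCC1(OCCO1)Cc1cc(OC)cc(O)c1C(=O)Oc1cc(O)c2c(c1I)C[C@]1(CCC[C@@H](C)O1)OC2=O
F13 | step 4 | (R)-5-hydroxy-N-methoxy-N-methylhexanamide | C[C@@H](O)CCCC(=O)N(C)OC
F14 | step 4 | (R)-5-(tert-butyldimethylsilyloxy)-N-methoxy-N-methylhexanamide | C[C@@H](O[Si](C)(C)C(C)(C)C)CCCC(=O)N(C)OC
F15 | step 4 | methyl 2,4-bis(benzyloxy)-6-[(6R)-6-(tert-butyldimethylsilyloxy)-2-oxoheptyl]benzoate | COC(=O)c1c(CC(=O)CCC[C@@H](C)O[Si](C)(C)C(C)(C)C)cc(OCc2ccccc2)cc1OCc1ccccc1
A1 | alternative 1 | target carrying a dioxolane on the side-chain ketone and a methoxymethyl ether on the C8 oxygen | CCCCCC1(OCCO1)Cc1cc(OC)cc2c1C(=O)Oc1cc(OCOC)c3c(c1O2)C[C@]1(CCC[C@@H](C)O1)OC3=O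
A2 | alternative 1 | (3S,6'R)-5-(ethynyloxy)-8-(methoxymethoxy)-6'-methyl-1-oxo-3',4',5',6'-tetrahydrospiro[isochromane-3,2'-pyran]-6-yl 4-(2-pentyl-1,3-dioxolan-2-yl)but-2-ynoate | CCCCCC1(OCCO1)CC#CC(=O)Oc1cc(OCOC)c2c(c1OC#C)C[C@]1(CCC[C@@H](C)O1)OC2=O
A3 | alternative 1 | methoxyacetylene | COC#C
A4 | alternative 2 | tert-butyl 2-({2-[(4R)-4-(tert-butyldimethylsilyloxy)pentyl]-1,3-dioxolan-2-yl}methyl)-3,6-dihydroxy-4-isopropoxybenzoate | CC(C)Oc1cc(O)c(C(=O)OC(C)(C)C)c(CC2(OCCO2)CCC[C@@H](C)O[Si](C)(C)C(C)(C)C)c1O
A5 | alternative 2 | tert-butyl (E)-4-{2-[(4R)-4-(tert-butyldimethylsilyloxy)pentyl]-1,3-dioxolan-2-yl}-3-(1-hydroxy-2-isopropoxy-4-oxocyclobut-2-en-1-yl)but-2-enoate (ring carbinol carbon of either configuration) | CC(C)OC1=CC(=O)C1(O)/C(CC1(OCCO1)CCC[C@@H](C)O[Si](C)(C)C(C)(C)C)=C/C(=O)OC(C)(C)C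
A6 | alternative 3 | (3S,6'R)-6,8-bis(benzyloxy)-6'-methyl-3',4',5',6'-tetrahydrospiro[isochromane-3,2'-pyran]-1-one | c1ccc(cc1)COc1cc(OCc2ccccc2)c2c(c1)C[C@]1(CCC[C@@H](C)O1)OC2=O
A7 | alternative 3 | 2-hydroxy-4-methoxy-6-[(2-pentyl-1,3-dioxolan-2-yl)methyl]benzoic acid | CCCCCC1(OCCO1)Cc1cc(OC)cc(O)c1C(=O)O
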